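**Plan**

1. The target is (2S)-5-hydroxy-7-methoxyflavanone with the same 2-hydroxy-5-(2-hydroxybenzyl)benzyl arm (rings D and E) on C6 and on C8 of ring A.
2. Enabling feature: each arm is held to ring A by a single CH2 whose second bond ends at the ring D carbon next to the phenol oxygen, and C6 and C8 are the only unsubstituted carbons of ring A in natural (S)-pinostrobin, which already contains rings A, B, C and C2.
3. Retrosynthesis: remove one acetate (O5) and four benzyl ethers, then cut both CH2–ring D bonds (benzylic chloride plus aryl bromide), then the C6–CH2 and C8–CH2 bonds (chloromethylation); the aryl bromide is cut between its inner CH2 and ring E (aryl Grignard reagent plus bromo-aldehyde).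
4. Forward: pinostrobin is acetylated and chloromethylated twice; rings D and E are joined by Grignard addition and ionic hydrogenation; both arms are attached in one nickel-catalysed electroreductive coupling; acetate methanolysis and hydrogenolysis finish. No ring is built.
5. Stereochemistry: the only stereocenter, C2 (S), is bought with (S)-pinostrobin; no step touches C2 or uses a base strong enough to open ring C by retro-oxa-Michael reaction.

Key step: step 5

Assumption: the three starting materials of the compound list are catalogue compounds, the flavanone as its natural (S) enantiomer.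
Remark: in steps 2, 5 and 7 one reagent converts several like sites in one operation; the partly converted species react on under the same conditions and are not numbered.

**Route**

Step 1
Reactants: 1 ((S)-pinostrobin, (2S)-5-hydroxy-7-methoxy-2-phenylchroman-4-one)
Product: 2 (2S)-7-methoxy-4-oxo-2-phenylchroman-5-yl acetate
Conditions: Ac2O (1.5 equiv), pyridine, DMAP (cat.), CH2Cl2, 0 °C → rt
Reagents that add atoms: acetic anhydride, CC(=O)OC(C)=O
Why: DMAP-catalysed O-acylation (nucleophilic catalysis) reaches even the phenol that is hydrogen-bonded to the C4 carbonyl, and pyridine at room temperature is too weak a base to enolise the ketone and open ring C, so C2 should stay (S).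

Step 2
Reactants: 2 ((2S)-7-methoxy-4-oxo-2-phenylchroman-5-yl acetate)
Product: 3 (2S)-6,8-bis(chloromethyl)-7-methoxy-4-oxo-2-phenylchroman-5-yl acetate
Conditions: MOMCl (excess), SnCl4 (0.3 equiv), CH2Cl2, 0 °C → rt; used promptly in step 5
Reagents that add atoms: chloromethyl methyl ether, COCCl
Why: Blanc-type chloromethylation (electrophilic aromatic substitution, then chloride exchange) can only strike C6 and C8, the two free ring A carbons that are each ortho or para to the ether oxygens on C7 and C8a, while ring B is unactivated and the cold aprotic Lewis-acid medium should leave the acetate and C2 alone.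

Step 3
Reactants: 4 (1-(benzyloxy)-2-bromobenzene) and 5 (4-(benzyloxy)-3-bromobenzaldehyde)
Product: 7 (±)-[4-(benzyloxy)-3-bromophenyl][2-(benzyloxy)phenyl]methanol, via 2-(benzyloxy)phenylmagnesium bromide 6 (not isolated)
Conditions: 4, Mg, I2 (cat.), THF, reflux; then 5, THF, −20 → 0 °C; aq. NH4Cl
Reagents that add atoms: none
Why: Grignard formation and 1,2-addition to the aldehyde, in which the aryl bromide of 5 does not exchange with an arylmagnesium halide at this temperature; the new carbinol centre is racemic and is removed in step 4.

Step 4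
Reactants: 7 ((±)-[4-(benzyloxy)-3-bromophenyl][2-(benzyloxy)phenyl]methanol)
Product: 8 1-(benzyloxy)-4-[2-(benzyloxy)benzyl]-2-bromobenzene
Conditions: Et3SiH (3 equiv), TFA (5 equiv), CH2Cl2, 0 °C
Reagents that add atoms: none
Why: Ionic hydrogenation, in which TFA ionises the doubly benzylic alcohol to a cation stabilised by the para- and ortho-benzyloxy groups and Et3SiH delivers hydride, under conditions that leave the aryl bromide and the benzyl ethers intact.

Step 5
Reactants: 3 ((2S)-6,8-bis(chloromethyl)-7-methoxy-4-oxo-2-phenylchroman-5-yl acetate) and 8 (1-(benzyloxy)-4-[2-(benzyloxy)benzyl]-2-bromobenzene, 2.5 equiv)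
Product: 9 (2S)-6,8-bis{2-(benzyloxy)-5-[2-(benzyloxy)benzyl]benzyl}-7-methoxy-4-oxo-2-phenylchroman-5-yl acetate
Conditions: NiBr2(dme) (10 mol %), 4,4'-di-tert-butyl-2,2'-bipyridine (12 mol %), n-Bu4NBr, DMA, undivided cell, Zn anode, reticulated vitreous carbon cathode, constant current, rt; 3 added slowly by syringe pump
Reagents that add atoms: none
Why: At the cathode the divalent nickel bipyridine complex is reduced to zerovalent nickel, which inserts into the C–Br bond of 8; monovalent nickel formed in the cycle abstracts chlorine from a chloromethyl group of 3, the benzylic radical is captured by the arylnickel bromide to give a trivalent aryl(benzyl)nickel species, and reductive elimination forms the CH2–ring D bond while the Zn anode supplies Zn2+ for the halide released. The closest known reaction type is the nickel-catalysed electroreductive (or Zn- or Mn-driven) cross-electrophile coupling of benzyl chlorides with aryl bromides to diarylmethanes, here run twice on one ring A. No ring is closed and no stereocenter is formed; C2 is safe because the medium holds neither base nor a polar organometallic reagent. The selectivity needed is cross- over homo-coupling, secured by the different activation of the two halides (two-electron oxidative addition for the aryl C–Br bond, radical formation for the benzylic C–Cl bond), by the excess of 8 and by the low stationary concentration of 3. Within 3 the two chloromethyl groups are meta to each other across C7 and cannot bond to one another, the 5-O-acetyl group leaves no phenol that could expel chloride as an ortho-quinone methide, and the nickel wave lies well positive of the reduction of the aryl ketone, the acetate and the benzyl ethers.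

Step 6
Reactants: 9 ((2S)-6,8-bis{2-(benzyloxy)-5-[2-(benzyloxy)benzyl]benzyl}-7-methoxy-4-oxo-2-phenylchroman-5-yl acetate)
Product: 10 (2S)-6,8-bis{2-(benzyloxy)-5-[2-(benzyloxy)benzyl]benzyl}-5-hydroxy-7-methoxy-2-phenylchroman-4-one
Conditions: HCl (1.25 M in MeOH), THF, rt → 40 °C
Reagents that add atoms: none
Why: Acid-catalysed transesterification of the aryl acetate with methanol, favoured by the hydrogen bond that the freed 5-OH forms to the C4 carbonyl; acid is chosen because alkoxide would open ring C and racemise C2, and the benzyl ethers are stable to it.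

Step 7
Reactants: 10 ((2S)-6,8-bis{2-(benzyloxy)-5-[2-(benzyloxy)benzyl]benzyl}-5-hydroxy-7-methoxy-2-phenylchroman-4-one)
Product: 11 5''-(2''''-hydroxybenzyl)uvarinol, (2S)-5-hydroxy-6,8-bis[2-hydroxy-5-(2-hydroxybenzyl)benzyl]-7-methoxy-2-phenylchroman-4-one
Conditions: H2 (1 atm), Pd/C (10 wt %), EtOAc–MeOH, rt
Reagents that add atoms: none
Why: Heterogeneous hydrogenolysis of the four aryl benzyl ethers, which should be cleaved much faster than the ring C benzylic C2–O1 bond or the chelated aryl ketone under neutral conditions at 1 atm, so C2 stays (S).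

**Compound list**

1 | (S)-pinostrobin, (2S)-5-hydroxy-7-methoxy-2-phenylchroman-4-one | O=C1C[C@@H](c2ccccc2)Oc2cc(OC)cc(O)c12 | starting material
2 | (2S)-7-methoxy-4-oxo-2-phenylchroman-5-yl acetate | O=C1C[C@@H](c2ccccc2)Oc2cc(OC)cc(OC(C)=O)c12 | intermediate
3 | (2S)-6,8-bis(chloromethyl)-7-methoxy-4-oxo-2-phenylchroman-5-yl acetate | O=C1C[C@@H](c2ccccc2)Oc2c(CCl)c(OC)c(CCl)c(OC(C)=O)c12 | intermediate
4 | 1-(benzyloxy)-2-bromobenzene | Brc1ccccc1OCc1ccccc1 | starting material
5 | 4-(benzyloxy)-3-bromobenzaldehyde | O=Cc1ccc(OCc2ccccc2)c(Br)c1 | starting material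
6 | 2-(benzyloxy)phenylmagnesium bromide | Br[Mg]c1ccccc1OCc1ccccc1 | intermediate (not isolated)
7 | (±)-[4-(benzyloxy)-3-bromophenyl][2-(benzyloxy)phenyl]methanol (racemic) | OC(c1ccc(OCc2ccccc2)c(Br)c1)c1ccccc1OCc1ccccc1 | intermediate
8 | 1-(benzyloxy)-4-[2-(benzyloxy)benzyl]-2-bromobenzene | Brc1cc(Cc2ccccc2OCc2ccccc2)ccc1OCc1ccccc1 | intermediate
9 | (2S)-6,8-bis{2-(benzyloxy)-5-[2-(benzyloxy)benzyl]benzyl}-7-methoxy-4-oxo-2-phenylchroman-5-yl acetate | O=C1C[C@@H](c2ccccc2)Oc2c(Cc3cc(Cc4ccccc4OCc4ccccc4)ccc3OCc3ccccc3)c(OC)c(Cc3cc(Cc4ccccc4OCc4ccccc4)ccc3OCc3ccccc3)c(OC(C)=O)c12 | intermediate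
10 | (2S)-6,8-bis{2-(benzyloxy)-5-[2-(benzyloxy)benzyl]benzyl}-5-hydroxy-7-methoxy-2-phenylchroman-4-one | O=C1C[C@@H](c2ccccc2)Oc2c(Cc3cc(Cc4ccccc4OCc4ccccc4)ccc3OCc3ccccc3)c(OC)c(Cc3cc(Cc4ccccc4OCc4ccccc4)ccc3OCc3ccccc3)c(O)c12 | intermediate
11 | 5''-(2''''-hydroxybenzyl)uvarinol, (2S)-5-hydroxy-6,8-bis[2-hydroxy-5-(2-hydroxybenzyl)benzyl]-7-methoxy-2-phenylchroman-4-one | COc1c(Cc2cc(Cc3ccccc3O)ccc2O)c(O)c2c(c1Cc1cc(Cc3ccccc3O)ccc1O)O[C@H](c1ccccc1)CC2=O | target

**Step count and risks**

Total steps: 7. Longest linear sequence: 5 steps (1 → 2 → 3 → 9 → 10 → 11; the arm branch 4/5 → 7 → 8 → 9 → 10 → 11 is equally long).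

Steps most likely to fail:

1. Step 5. The benzylic chloride may homo-couple reductively to bibenzyl-type oligomers, either partner may be hydrodehalogenated, or radical capture at the doubly ortho-flanked benzylic carbons may be too slow and stop after one arm. The fallback sets out from 8. Bromine–lithium exchange (n-BuLi, THF, −78 °C) should give {2-(benzyloxy)-5-[2-(benzyloxy)benzyl]phenyl}lithium F1, and ZnCl2 should convert it into {2-(benzyloxy)-5-[2-(benzyloxy)benzyl]phenyl}zinc chloride F2. A Negishi coupling of F2 (2.5 equiv) with 3 (Pd(OAc)2, SPhos, THF, rt → 40 °C) then forms the same two CH2–ring D bonds by a two-electron palladium cycle and comes back to the route at 9. The arylzinc reagent is mild enough for the ketone, the acetate and C2.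

2. Step 2. The first-formed benzylic chloride may alkylate ring A of a second molecule (diarylmethane oligomers), the reaction may stall after one substitution, or the Lewis acid may open ring C and erode C2. The fallback sets out from 1. Twofold Mannich aminomethylation with N,N-dimethylmethyleneiminium iodide (MeCN, rt → 50 °C, no added amine) at the positions ortho and para to the free 5-OH should give (2S)-6,8-bis[(dimethylamino)methyl]-5-hydroxy-7-methoxy-2-phenylchroman-4-one F3. O-Acetylation (Ac2O, DMAP cat., CH2Cl2, rt) should give (2S)-6,8-bis[(dimethylamino)methyl]-7-methoxy-4-oxo-2-phenylchroman-5-yl acetate F4. Ethyl chloroformate (CH2Cl2, 0 °C → rt) then exchanges each benzylic dimethylamino group for chloride (von Braun-type cleavage of a benzylic tertiary amine) and comes back to the route at 3.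

3. Step 7. Over-reduction (hydrogenolytic opening of ring C at the benzylic C2–O1 bond or reduction of the C4 ketone) or stalling before all four ethers are cleaved may occur. The fallback sets out from 10 and uses Lewis-acid debenzylation with BCl3 and pentamethylbenzene as cation scavenger (CH2Cl2, −78 °C), which spares the unchelated 7-OMe group and comes back directly at 11; no new compound is formed on the way (F0).

**Further compounds**

F1 | step 5 | {2-(benzyloxy)-5-[2-(benzyloxy)benzyl]phenyl}lithium | [Li]c1cc(Cc2ccccc2OCc2ccccc2)ccc1OCc1ccccc1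
F2 | step 5 | {2-(benzyloxy)-5-[2-(benzyloxy)benzyl]phenyl}zinc chloride | Cl[Zn]c1cc(Cc2ccccc2OCc2ccccc2)ccc1OCc1ccccc1
F3 | step 2 | (2S)-6,8-bis[(dimethylamino)methyl]-5-hydroxy-7-methoxy-2-phenylchroman-4-one | O=C1C[C@@H](c2ccccc2)Oc2c(CN(C)C)c(OC)c(CN(C)C)c(O)c12
F4 | step 2 | (2S)-6,8-bis[(dimethylamino)methyl]-7-methoxy-4-oxo-2-phenylchroman-5-yl acetate | O=C1C[C@@H](c2ccccc2)Oc2c(CN(C)C)c(OC)c(CN(C)C)c(OC(C)=O)c12
F0 | step 7 | none | none
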